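**Strategy.** The spiro centre C3 and the C10 carbinol are traced back to one event. In the trans-hydrindane, chair ring B holds an axial carbonyl arm on C3 1,3-syn to the axial hydrogen on C10. Photolysis of the N-iodo derivative of a C3 gem-dicarboxamide should therefore let only the axial amidyl radical take H10 by 1,5-transfer, and oxygen capture closes a C2–O–C10 γ-lactone bridge. One operation makes the C10–O bond with its configuration and tells C2 (lactone) from C4 (amide). The precursor is the limonene-derived hydrindane diamide with equatorial C10 methyl and C14 acetate. The lactone/ester pair later steers a diketone dianion to build ring A, and gem-diprenylation at C1 finishes.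

Key step: step 12

Numbering used throughout: ring A = C1 (carries both prenyl groups), C2 (C=O), C3 (spiro), C4 (C=O), C5 (carries the isobutyryl group), C6 (enol carbon); ring B = C3, C7, C8, C9, C10, C11; ring C = C8, C9, C12, C13, C14; C10 and C14 each carry CH3 and O. In 26 the hydrindane is trans-fused, the C10 hydroxyl is axial and syn to the C2 carbonyl, and the C14 hydroxyl is cis to C7.

Assumption: 26 is handled as the C6 enol tautomer drawn; epoxide 2 is carried as its cis/trans mixture because both isomers converge in step 2.

Step 1
Reactants: 1 (S)-limonene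
Product: 2 (4S)-limonene 1,2-oxide (cis/trans mixture at the epoxide)
Conditions: mCPBA (1.0 equiv), NaHCO3, CH2Cl2, 0 °C
Reagents that add atoms: mCPBA, O=C(OO)c1cccc(Cl)c1
Why: Prilezhaev epoxidation should take the more electron-rich trisubstituted ring alkene and leave the isopropenyl group; the limonene stereocenter (later C9) is untouched and the epoxide diastereomers are irrelevant.

Step 2
Reactants: 2 (4S)-limonene 1,2-oxide
Product: 3 (3S)-6-oxo-3-(prop-1-en-2-yl)heptanal
Conditions: H5IO6, THF–H2O, 0 → 20 °C
Reagents that add atoms: water, O
Why: Periodic acid should open the epoxide to the 1,2-diol and cleave it in the same pot (Malaprade glycol cleavage), giving the keto aldehyde from either epoxide isomer without touching the 1,1-disubstituted alkene.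

Step 3
Reactants: 3 (3S)-6-oxo-3-(prop-1-en-2-yl)heptanal
Product: 4 (5R)-2-methyl-5-(prop-1-en-2-yl)cyclopent-1-ene-1-carbaldehyde
Conditions: piperidine (cat.), AcOH (cat.), PhMe, 80 °C, −H2O
Reagents that add atoms: none
Why: Amine-catalysed intramolecular aldol condensation (enamine of the aldehyde adds to the methyl ketone, five-ring closure, then dehydration) should form the C8–C14 bond of ring C while the non-enolisable C9 centre is retained.

Step 4
Reactants: 4 (5R)-2-methyl-5-(prop-1-en-2-yl)cyclopent-1-ene-1-carbaldehyde
Product: 5 epoxy aldehyde (C8–C14 epoxide, oxygen trans to the isopropenyl group)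
Conditions: 30% H2O2, NaOH (aq., cat.), MeOH, 0 °C
Reagents that add atoms: hydrogen peroxide, OO
Why: Weitz–Scheffer nucleophilic epoxidation: hydroperoxide adds to the β-carbon C14 and the enolate closes on oxygen at C8 on the face opposite the neighbouring C9 isopropenyl group, which sets the C14–O configuration; the isolated alkene is inert to the nucleophilic oxidant.

Step 5
Reactants: 5 epoxy aldehyde
Product: 7 (1S,2S,3S)-2-(hydroxymethyl)-1-methyl-3-(prop-1-en-2-yl)cyclopentan-1-ol, via hydroxy aldehyde 6 (not isolated)
Conditions: SmI2 (2.2 equiv), THF–MeOH, −78 °C; pH 7 buffer, crude into CH2Cl2, DBU (0.1 equiv), 0 °C; then MeOH, NaBH4, 0 °C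
Reagents that add atoms: none
Why: Two-electron reduction of the α,β-epoxy aldehyde by SmI2 cleaves only the Cα–O bond (C8–O) and keeps C14–O; base equilibration of the enolisable aldehyde should then place the formyl group at C8 trans to both the C9 isopropenyl and the C14 methyl groups (thermodynamic control, since kinetic protonation alone may give the all-cis epimer), and NaBH4 reduction gives the 1,3-diol.

Step 6
Reactants: 7 (1S,2S,3S)-2-(hydroxymethyl)-1-methyl-3-(prop-1-en-2-yl)cyclopentan-1-ol
Product: 8 primary tosylate (C7–OTs, free C14–OH)
Conditions: TsCl (1.1 equiv), pyridine, CH2Cl2, 0 °C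
Reagents that add atoms: 4-toluenesulfonyl chloride, Cc1ccc(cc1)S(Cl)(=O)=O
Why: Sulfonylation should be selective for the primary alcohol, the tertiary C14 carbinol being inert to TsCl/pyridine at 0 °C.

Step 7
Reactants: 8 primary tosylate
Product: 9 tosylate acetate (C7–OTs, C14–OAc)
Conditions: Ac2O, DMAP, Et3N, CH2Cl2, 25 °C
Reagents that add atoms: acetic anhydride, CC(=O)OC(C)=O
Why: DMAP-catalysed acyl transfer acetylates the tertiary alcohol; the acetate blocks alkoxide and alkoxy-radical chemistry at C14 and supplies the inductive deactivation of the neighbouring C8–H needed in step 12.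

Step 8
Reactants: 9 tosylate acetate
Product: 10 allylic chloride (C9 carries a 3-chloroprop-1-en-2-yl group)
Conditions: Ca(OCl)2, CO2 (solid), CH2Cl2–H2O, 0 °C
Reagents that add atoms: calcium hypochlorite, [Ca+2].[O-]Cl.[O-]Cl
Why: Ene-type allylic chlorination of the isopropenyl group by HOCl generated in situ should take a methyl hydrogen and give the 2-(chloromethyl)allyl unit (its two CH2 termini are equivalent for step 9) without affecting C9, the tosylate or the acetate.

Step 9
Reactants: 10 allylic chloride; 11 malononitrile
Product: 13 trans-hydrindane 3,3-dicarbonitrile with exocyclic methylene at C10 and C14 acetate, via allylated malononitrile 12 (not isolated)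
Conditions: K2CO3 (2.5 equiv), DMF (0.02 M), 20 → 50 °C
Reagents that add atoms: malononitrile, N#CCC#N
Why: Double alkylation of malononitrile: intermolecular SN2 (or SN2′, same product) at the allylic chloride, then 6-exo-tet closure of the stabilised carbanion on the primary tosylate, forms C3–C11 and C3–C7 and closes ring B with no new stereocenter.

Step 10
Reactants: 13 exocyclic-methylene dinitrile
Product: 14 trans-hydrindane 3,3-dicarbonitrile with equatorial C10 methyl and C14 acetate
Conditions: Mn(dpm)3 (10 mol%; dpm = 2,2,6,6-tetramethylheptane-3,5-dionate), PhSiH3, t-BuOOH, i-PrOH, 22 °C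
Reagents that add atoms: none
Why: Metal-hydride hydrogen-atom-transfer hydrogenation: H• adds to the exocyclic CH2 and the tertiary C10 radical takes its second hydrogen along the axial trajectory, which should give the thermodynamically preferred equatorial methyl (axial H10), where heterogeneous hydrogenation would favour the axial methyl; nitriles and acetate are inert.

Step 11
Reactants: 14 C10-methyl dinitrile
Product: 15 hydrindane C3 gem-dicarboxamide with equatorial C10 methyl and C14 acetate
Conditions: PtH(PMe2OH)(PMe2O)2H (5 mol%), EtOH–H2O, 80 °C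
Reagents that add atoms: water, O
Why: Platinum-catalysed hydration of nitriles under neutral conditions stops at the primary amide, reaches hindered quaternary nitriles and should leave the tertiary acetate intact.

Step 12
Reactants: 15 gem-dicarboxamide
Product: 18 bridged γ-lactone primary amide (lactone carbonyl C2, amide C4, C14 acetate), via N-iodoamide 16 (not isolated), via iminolactone 17 (not isolated)
Conditions: PhI(OAc)2 (2.5 equiv) premixed with I2 (1.0 equiv), CH2Cl2–MeCN, visible light (tungsten lamp), 20 °C; aq. Na2S2O3; then 1 M HCl, THF, 20 °C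
Reagents that add atoms: water, O
Why: Acetyl hypoiodite formed from PhI(OAc)2 and I2 N-iodinates the carboxamides, light homolyses N–I, and the amidyl radical of the axial C3 arm takes the syn-axial H10 by 1,5-hydrogen transfer through a six-membered transition state; the tertiary C10 radical is iodinated and the C10–I bond is displaced (or ionised and captured) by the amide oxygen to give iminolactone 17, which dilute acid hydrolyses to the γ-lactone. The closest known reaction type is the photolysis of N-iodoamides to γ-lactones (Hofmann–Löffler–Freytag type) run with a hypervalent iodine oxidant. The ring closes in the 5-exo-tet mode (O onto C10) and gives a 6-oxabicyclo[3.2.1]octan-7-one. At C10 the oxygen can only enter on the axial face where the tethered carbonyl sits, so C–O replaces the axial C–H with retention and the methyl stays equatorial; C3 becomes stereogenic because only the axial carboxamide can bridge to C10, so the trans-fused chair of ring B controls both centres. The step needs H10 over H8 selectivity (both are 1,3-syn-axial to the radical): H8 is deactivated toward the electrophilic amidyl radical by the vicinal C14 acetoxy group and is flanked by the quaternary C14, while the equatorial amidyl radical has no hydrogen within 1,5-reach and is returned to the amide by the thiosulfate quench. Premixing PhI(OAc)2 with I2 in a base-free, non-nucleophilic medium should keep Hofmann-type rearrangement of the primary amides slow relative to N-iodination and photolysis.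

Step 13
Reactants: 18 lactone amide
Product: 20 lactone methyl ester (C4 = CO2Me, C14 acetate), via imidate salt 19 (not isolated)
Conditions: Me3OBF4 (1.5 equiv), CH2Cl2, 20 °C; then H2O (pH 3), 20 °C
Reagents that add atoms: trimethyloxonium tetrafluoroborate, C[O+](C)C.F[B-](F)(F)F; water, O
Why: O-Methylation of the primary amide gives the imidate salt, which in weakly acidic water loses ammonium (Pinner-type hydrolysis) to the methyl ester; lactone and acetate carbonyl oxygens are too weakly nucleophilic to be alkylated and no stereocenter is touched.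

Step 14
Reactants: 20 lactone methyl ester; 21 5-methylhexane-2,4-dione
Product: 24 spiro acyl trione diol (ring A with C1H2, free C10–OH and C14–OH), via triketone ester 22 (not isolated), via trione acetate 23 (not isolated)
Conditions: 21 (3 equiv), LiN(i-Pr)2 (6 equiv), THF, −78 → 0 °C; add 20, −78 → 50 °C; then MeOH, 60 °C; 1 M HCl work-up
Reagents that add atoms: 5-methylhexane-2,4-dione, CC(=O)CC(=O)C(C)C
Why: Claisen acylation of the terminal carbanion of the diketone dianion by the strained, more electrophilic lactone carbonyl C2 forms C1–C2 and frees the C10 alkoxide, Dieckmann closure of C5 on the C4 methyl ester (6-exo-trig) then builds ring A so that the C3 configuration fixed in step 12 is carried over, and methanolysis removes the C14 acetate from the base-stable enolate.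

Step 15
Reactants: 24 spiro acyl trione diol; 25 prenyl bromide
Product: 26 target CNP0273836.6
Conditions: NaOMe (3.3 equiv), MeOH, 0 °C; prenyl bromide (2.4 equiv), 0 → 20 °C; 1 M HCl work-up
Reagents that add atoms: prenyl bromide, CC(C)=CCBr
Why: Twofold C-alkylation of the doubly activated C1 methylene of the cyclic triketone enolate in a protic medium, the classical route to gem-diprenyl acylphloroglucinol-derived triones, should leave the acyl-bearing C5, the enol oxygen and the tertiary alcohols unalkylated and creates no stereocenter.

**Compound list**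

1 | (S)-limonene | CC1=CC[C@H](CC1)C(C)=C | starting material
2 | (4S)-1-methyl-4-(prop-1-en-2-yl)-7-oxabicyclo[4.1.0]heptane, cis/trans mixture at the epoxide | CC12OC1C[C@H](CC2)C(C)=C | intermediate
3 | (3S)-6-oxo-3-(prop-1-en-2-yl)heptanal | O=CC[C@H](CCC(C)=O)C(C)=C | intermediate
4 | (5R)-2-methyl-5-(prop-1-en-2-yl)cyclopent-1-ene-1-carbaldehyde | O=CC1=C(C)CC[C@@H]1C(C)=C | intermediate
5 | 5-methyl-2-(prop-1-en-2-yl)-6-oxabicyclo[3.1.0]hexane-1-carbaldehyde, epoxide oxygen trans to the isopropenyl group | O=C[C@]12O[C@@]1(C)CC[C@@H]2C(C)=C | intermediate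
6 | 2-hydroxy-2-methyl-5-(prop-1-en-2-yl)cyclopentane-1-carbaldehyde, CHO cis to OH and trans to isopropenyl | O=C[C@@H]1[C@H](CC[C@]1(C)O)C(C)=C | intermediate (not isolated)
7 | (1S,2S,3S)-2-(hydroxymethyl)-1-methyl-3-(prop-1-en-2-yl)cyclopentan-1-ol | OC[C@@H]1[C@H](CC[C@]1(C)O)C(C)=C | intermediate
8 | primary 4-toluenesulfonate of 7 | Cc1ccc(cc1)S(=O)(=O)OC[C@@H]1[C@H](CC[C@]1(C)O)C(C)=C | intermediate
9 | tertiary acetate of 8 | Cc1ccc(cc1)S(=O)(=O)OC[C@@H]1[C@H](CC[C@]1(C)OC(C)=O)C(C)=C | intermediate
10 | 9 with the isopropenyl group chlorinated to 3-chloroprop-1-en-2-yl | Cc1ccc(cc1)S(=O)(=O)OC[C@@H]1[C@H](CC[C@]1(C)OC(C)=O)C(=C)CCl | intermediate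
11 | malononitrile | N#CCC#N | starting material
12 | mono-allylated malononitrile still carrying the tosylate | Cc1ccc(cc1)S(=O)(=O)OC[C@@H]1[C@H](CC[C@]1(C)OC(C)=O)C(=C)CC(C#N)C#N | intermediate (not isolated)
13 | trans-hydrindane 3,3-dicarbonitrile, C10 exocyclic methylene, C14 acetate | N#CC1(C#N)C[C@@H]2[C@H](CC[C@]2(C)OC(C)=O)C(=C)C1 | intermediate
14 | trans-hydrindane 3,3-dicarbonitrile, equatorial C10 methyl, C14 acetate | N#CC1(C#N)C[C@@H]2[C@H](CC[C@]2(C)OC(C)=O)[C@@H](C)C1 | intermediate
15 | trans-hydrindane 3,3-dicarboxamide, equatorial C10 methyl, C14 acetate (key-step precursor) | NC(=O)C1(C(N)=O)C[C@@H]2[C@H](CC[C@]2(C)OC(C)=O)[C@@H](C)C1 | intermediate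
16 | 15 with the axial carboxamide N-iodinated | NC(=O)[C@@]1(C(=O)NI)C[C@@H]2[C@H](CC[C@]2(C)OC(C)=O)[C@@H](C)C1 | intermediate (not isolated)
17 | bridged iminolactone (C2=NH, O on C10), equatorial carboxamide | NC(=O)[C@@]12C[C@@H]3[C@H](CC[C@]3(C)OC(C)=O)[C@@](C)(C1)OC2=N | intermediate (not isolated)
18 | bridged γ-lactone primary amide (lactone C2–O–C10, amide C4, C14 acetate; key-step product) | NC(=O)[C@@]12C[C@@H]3[C@H](CC[C@]3(C)OC(C)=O)[C@@](C)(C1)OC2=O | intermediate
19 | O-methyl imidate tetrafluoroborate of 18 | COC(=[NH2+])[C@@]12C[C@@H]3[C@H](CC[C@]3(C)OC(C)=O)[C@@](C)(C1)OC2=O.F[B-](F)(F)F | intermediate (not isolated)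
20 | bridged γ-lactone methyl ester (C4 = CO2Me, C14 acetate) | COC(=O)[C@@]12C[C@@H]3[C@H](CC[C@]3(C)OC(C)=O)[C@@](C)(C1)OC2=O | intermediate
21 | 5-methylhexane-2,4-dione | CC(=O)CC(=O)C(C)C | starting material
22 | open triketone methyl ester with free C10–OH and C14 acetate | CC(C)C(=O)CC(=O)CC(=O)[C@@]1(C[C@@H]2[C@H](CC[C@]2(C)OC(C)=O)[C@](C)(O)C1)C(=O)OC | intermediate (not isolated)
23 | spiro acyl trione with C1H2, free C10–OH and C14 acetate | C1C(=O)[C@@]2(C[C@@H]3[C@H](CC[C@]3(C)OC(C)=O)[C@](C)(O)C2)C(=O)C(C(=O)C(C)C)=C1O | intermediate (not isolated)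
24 | spiro acyl trione with C1H2 and free C10–OH and C14–OH | C1C(=O)[C@@]2(C[C@@H]3[C@H](CC[C@]3(C)O)[C@](C)(O)C2)C(=O)C(C(=O)C(C)C)=C1O | intermediate
25 | prenyl bromide | CC(C)=CCBr | starting material
26 | CNP0273836.6 | CC(C)=CCC1(CC=C(C)C)C(=O)[C@@]2(C[C@@H]3[C@H](CC[C@]3(C)O)[C@](C)(O)C2)C(=O)C(C(=O)C(C)C)=C1O | target

**Step count.** Total: 15 steps. Longest linear sequence: 15 steps, from 1 to 26.

**Steps most likely to fail, with fallbacks**

1. Step 12. Hydrogen abstraction at the ring-fusion C8–H in place of C10–H, or Hofmann-type rearrangement of the primary amides under the oxidant, would erode the lactone. The fallback makes the C10–O bond by a polar alkene cyclisation and sets out from 13. Hydration of both nitriles with the same platinum catalyst should give the alkene diamide F1. Iodolactonisation (I2, NaHCO3, MeCN–H2O, then dilute HCl), in which only the axial carboxamide oxygen can reach the C10 end of the iodonium ion (5-exo), should give the iodomethyl lactone amide F2. Bu3SnH/AIBN (PhMe, 80 °C) removes the iodine and the sequence comes back to the route at 18.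

2. Step 5. Protonation of the samarium enolate from the less hindered face, followed by incomplete equilibration or by loss of water back to enal 4 (or retro-aldol opening), would spoil C8. The fallback sets C8 by C–C instead of C–H bond formation and sets out from 3. Amine-catalysed α-chlorination (NCS, L-prolinamide cat., CH2Cl2, 0 °C) gives the α-chloro keto aldehyde F3. Pinnick oxidation (NaClO2, NaH2PO4, 2-methylbut-2-ene) gives the α-chloro keto acid F4, and TMSCHN2 the α-chloro keto ester F5. SmI2 (THF, −78 °C) then triggers an intramolecular Reformatsky addition to the methyl ketone through a chelated transition state, which should give the β-hydroxy ester F6 with OH cis to the ester and the ester trans to the isopropenyl group. LiAlH4 reduction comes back to the route at 7.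

3. Step 14. Acylation of the dianion terminus by the methyl ester before the lactone would reverse the sense of ring A at C3, and the Dieckmann closure on the neopentyl-type ester may stall. The fallback enforces the order of bond formation with an acyl chloride and sets out from 18. Nitrosative hydrolysis (NaNO2, aq. H2SO4–AcOH, 0 °C) gives the lactone acid F7, and (COCl)2 with DMF (cat.) the lactone acid chloride F8. C-Acylation of the magnesium enolate of 21 (MgCl2, pyridine, CH2Cl2) gives the triacylmethane F9, with C4–C5 made first. LiN(i-Pr)2 (3 equiv, THF, −78 → 20 °C) then generates the terminal methyl carbanion, which attacks the lactone carbonyl (6-exo-trig) to give 23. MeOH at 60 °C comes back to the route at 24.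

Further compounds
F1 | step 12 | alkene diamide (3,3-dicarboxamide with C10 exocyclic methylene, C14 acetate) | NC(=O)C1(C(N)=O)C[C@@H]2[C@H](CC[C@]2(C)OC(C)=O)C(=C)C1
F2 | step 12 | iodomethyl lactone amide (18 with CH2I in place of the C10 methyl) | NC(=O)[C@@]12C[C@@H]3[C@H](CC[C@]3(C)OC(C)=O)[C@@](CI)(C1)OC2=O
F3 | step 5 | α-chloro keto aldehyde, (3R)-2-chloro-6-oxo-3-(prop-1-en-2-yl)heptanal, mixture at C2 | O=CC(Cl)[C@H](CCC(C)=O)C(C)=C
F4 | step 5 | α-chloro keto acid | OC(=O)C(Cl)[C@H](CCC(C)=O)C(C)=C
F5 | step 5 | α-chloro keto ester (methyl ester) | COC(=O)C(Cl)[C@H](CCC(C)=O)C(C)=C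
F6 | step 5 | β-hydroxy ester, methyl 2-hydroxy-2-methyl-5-(prop-1-en-2-yl)cyclopentane-1-carboxylate, ester cis to OH and trans to isopropenyl | COC(=O)[C@@H]1[C@H](CC[C@]1(C)O)C(C)=C
F7 | step 14 | lactone acid (C4 = CO2H) | OC(=O)[C@@]12C[C@@H]3[C@H](CC[C@]3(C)OC(C)=O)[C@@](C)(C1)OC2=O
F8 | step 14 | lactone acid chloride (C4 = COCl) | ClC(=O)[C@@]12C[C@@H]3[C@H](CC[C@]3(C)OC(C)=O)[C@@](C)(C1)OC2=O
F9 | step 14 | triacylmethane (C5 carries acetyl, isobutyryl and the C4 acyl group of the lactone) | CC(=O)C(C(=O)C(C)C)C(=O)[C@@]12C[C@@H]3[C@H](CC[C@]3(C)OC(C)=O)[C@@](C)(C1)OC2=O
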